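**Retrosynthetic overview**
1. Target 10 ⇒ (E)-chalcone 6: ring C is cut at O1–C2 and at C3–OH. Forward, one pot closes ring C through a C–O bond (oxa-Michael) and installs the C3–O bond by oxygen transfer from nitrosobenzene (key step, new).
2. 6 ⇒ acetophenone 4 + isovanillin 5 (Claisen–Schmidt condensation).
3. 4 ⇒ triol 3 (para-selective O-methylation) ⇒ phloroacetophenone 1 + two prenyl bromide 2 (double nuclear C-prenylation).
4. Ring order: rings A and B are bought (1 and 5); ring C is the only ring formed, and it is formed last. Ring A of 4 is symmetric, so both ortho-OH groups give the same ring-C product.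

Assumption: the target has no stereocenter (it is achiral), so the compound as drawn is the single species to be made.

**Step 1**
Reactants: 1 phloroacetophenone (2',4',6'-trihydroxyacetophenone); 2 prenyl bromide (1-bromo-3-methylbut-2-ene)
Product: 3 1-[2,4,6-trihydroxy-3,5-bis(3-methylbut-2-en-1-yl)phenyl]ethan-1-one
Conditions: 2 (2.2 equiv), KOH (10% aq, 2.5 equiv), 0 °C → 25 °C, 3 h
Reagents that add atoms: none
Why: Nuclear (C-)prenylation of a phloroglucinol phenolate: in water the delocalised anion of 1 reacts with the soft allylic bromide through its two equivalent ring carbons C3 and C5 (SN2 C-alkylation, then re-aromatisation), giving the 3,5-di-C-prenyl ketone in modest yield after chromatography from mono-, O- and gem-dialkylated by-products; no stereocenter is formed.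

**Step 2**
Reactants: 3 1-[2,4,6-trihydroxy-3,5-bis(3-methylbut-2-en-1-yl)phenyl]ethan-1-one
Product: 4 1-[2,6-dihydroxy-4-methoxy-3,5-bis(3-methylbut-2-en-1-yl)phenyl]ethan-1-one
Conditions: Me2SO4 (1.05 equiv), K2CO3 (1.1 equiv), acetone, 25 °C
Reagents that add atoms: dimethyl sulfate, COS(=O)(=O)OC
Why: Williamson O-methylation under pKa control: one equivalent of weak base ionises only the 4-OH (para to the acetyl group, hence the most acidic) while the two ortho-OH groups are tied to the carbonyl by hydrogen bonding and stay protonated, so the hard electrophile Me2SO4 methylates O-4 only and cannot touch the prenyl alkenes; no stereocenter is formed.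

**Step 3**
Reactants: 4 1-[2,6-dihydroxy-4-methoxy-3,5-bis(3-methylbut-2-en-1-yl)phenyl]ethan-1-one; 5 isovanillin (3-hydroxy-4-methoxybenzaldehyde)
Product: 6 (E)-1-[2,6-dihydroxy-4-methoxy-3,5-bis(3-methylbut-2-en-1-yl)phenyl]-3-(3-hydroxy-4-methoxyphenyl)prop-2-en-1-one
Conditions: KOH (50% aq, 6 equiv), EtOH, 0 → 25 °C, 48 h, Ar; then 1 M HCl, 0 °C
Reagents that add atoms: none
Why: Claisen–Schmidt (crossed aldol) condensation: the methyl ketone enolate of 4 adds to the non-enolisable aldehyde 5, whose meta-phenoxide cannot deactivate the formyl group by resonance, and E1cB loss of water gives the conjugated enone with the thermodynamically favoured E geometry, the prenyl groups being inert to aqueous base.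

**Step 4**
Reactants: 6 (E)-1-[2,6-dihydroxy-4-methoxy-3,5-bis(3-methylbut-2-en-1-yl)phenyl]-3-(3-hydroxy-4-methoxyphenyl)prop-2-en-1-one
Product: 10 target flavonol (3,5,3'-trihydroxy-7,4'-dimethoxy-6,8-diprenylflavone), via racemic 5-hydroxyflavanone 7 (not isolated), via 3-(anilinooxy)flavanone 8 (not isolated), via flavan-3,4-dione 9 (not isolated)
Conditions: pyrrolidine (30 mol %), AcOH (30 mol %), degassed DMSO, 30 °C, 2 h; PhNO (2.2 equiv, added over 4 h); then Et3N (1 equiv), 40 °C, 1 h; Ar
Reagents that add atoms: nitrosobenzene, O=Nc1ccccc1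
Why: Proposed new method: an amine-catalysed oxa-Michael / O-nitroso-aldol / N–O-cleavage cascade that converts a 2'-hydroxychalcone into a flavonol with nitrosobenzene as a four-electron oxidant – pyrrolidinium acetate first closes ring C through the O1–C2 bond (6-endo oxa-Michael to 7, from either of the two equivalent ortho-OH groups), the pyrrolidine enamine of 7 then attacks the oxygen of acid-activated PhNO with C3 (O-selective nitroso aldol, as known for cyclohexanone enamines with carboxylic acid co-catalysts) to give 8, and Et3N triggers a Kornblum–DeLaMare-type E1cB loss of aniline across the weak N–O bond to the 3,4-dione 9, which tautomerises irreversibly to the aromatic 3-hydroxy-4-pyranone 10; the closest known reaction types are the proline-type α-aminoxylation of ketones with nitrosobenzene and the Kornblum–DeLaMare fragmentation of α-peroxy ketones, neither shown on chalcones or flavanones, and because no epoxide or electrophilic oxygen-transfer reagent is involved, the aurone pathway of peroxide-based oxidative cyclisations is closed and the prenyl alkenes and free phenols are spared; C2 and C3 both end up sp2, so no stereocenter remains.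

**Compound list**
1 | phloroacetophenone, 1-(2,4,6-trihydroxyphenyl)ethan-1-one | CC(=O)c1c(O)cc(O)cc1O | starting material
2 | prenyl bromide, 1-bromo-3-methylbut-2-ene | CC(C)=CCBr | starting material
3 | 1-[2,4,6-trihydroxy-3,5-bis(3-methylbut-2-en-1-yl)phenyl]ethan-1-one | CC(=O)c1c(O)c(CC=C(C)C)c(O)c(CC=C(C)C)c1O | intermediate
4 | 1-[2,6-dihydroxy-4-methoxy-3,5-bis(3-methylbut-2-en-1-yl)phenyl]ethan-1-one | CC(=O)c1c(O)c(CC=C(C)C)c(OC)c(CC=C(C)C)c1O | intermediate
5 | isovanillin, 3-hydroxy-4-methoxybenzaldehyde | COc1ccc(C=O)cc1O | starting material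
6 | (E)-1-[2,6-dihydroxy-4-methoxy-3,5-bis(3-methylbut-2-en-1-yl)phenyl]-3-(3-hydroxy-4-methoxyphenyl)prop-2-en-1-one | COc1ccc(/C=C/C(=O)c2c(O)c(CC=C(C)C)c(OC)c(CC=C(C)C)c2O)cc1O | intermediate
7 | 5-hydroxy-2-(3-hydroxy-4-methoxyphenyl)-7-methoxy-6,8-bis(3-methylbut-2-en-1-yl)chroman-4-one (racemic) | COc1ccc(C2CC(=O)c3c(O)c(CC=C(C)C)c(OC)c(CC=C(C)C)c3O2)cc1O | intermediate
8 | 5-hydroxy-2-(3-hydroxy-4-methoxyphenyl)-7-methoxy-6,8-bis(3-methylbut-2-en-1-yl)-3-[(phenylamino)oxy]chroman-4-one (racemic, 2,3-trans expected, configuration of no consequence) | COc1ccc(C2Oc3c(CC=C(C)C)c(OC)c(CC=C(C)C)c(O)c3C(=O)C2ONc4ccccc4)cc1O | intermediate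
9 | 5-hydroxy-2-(3-hydroxy-4-methoxyphenyl)-7-methoxy-6,8-bis(3-methylbut-2-en-1-yl)chroman-3,4-dione (racemic, keto tautomer of 10) | COc1ccc(C2Oc3c(CC=C(C)C)c(OC)c(CC=C(C)C)c(O)c3C(=O)C2=O)cc1O | intermediate
10 | 3,5-dihydroxy-2-(3-hydroxy-4-methoxyphenyl)-7-methoxy-6,8-bis(3-methylbut-2-en-1-yl)-4H-chromen-4-one (achiral) | COc1ccc(-c2oc3c(CC=C(C)C)c(OC)c(CC=C(C)C)c(O)c3c(=O)c2O)cc1O | target

**Step count and risks**
Total step count: 4. Longest linear sequence: 4 steps (1 → 3 → 4 → 6 → 10); 2 and 5 are bought.

The three steps most likely to fail: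

Step 4 (the proposed new cascade). The risks are:
- slow enamine formation from the chelated aryl ketone;
- N- instead of O-attack on PhNO, which would end in a 3-anilinoflavone;
- a nitroso-ene reaction at the prenyl groups (kept down by slow addition of PhNO);
- loss of PhNO to the aniline by-product (hence 2.2 equiv).

The fallback uses known chemistry, sets out from 6 and comes back to the route at 10. MOMCl (2.5 equiv) and iPr2NEt in CH2Cl2 cap the ring-B hydroxyl and one of the two equivalent ortho-hydroxyls (the chelated one stays free), giving (E)-1-[2-hydroxy-4-methoxy-6-(methoxymethoxy)-3,5-bis(3-methylbut-2-en-1-yl)phenyl]-3-[4-methoxy-3-(methoxymethoxy)phenyl]prop-2-en-1-one F1. The classical Algar–Flynn–Oyamada oxidation (30% H2O2, aq NaOH, MeOH/THF, 0 °C → rt; the nucleophilic peroxide does not attack prenyl alkenes) then gives 3-hydroxy-7-methoxy-5-(methoxymethoxy)-2-[4-methoxy-3-(methoxymethoxy)phenyl]-6,8-bis(3-methylbut-2-en-1-yl)-4H-chromen-4-one F2. HCl (1 M) in MeOH at 40 °C removes both MOM groups to give 10.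

Step 3 (condensation with all phenols free). The acetyl group sits between two phenoxides, so enolate formation is slow and conversion may stall. The fallback sets out from 4 and 5 and comes back at 6. Compound 4 with NaH and MOMCl in DMF (0 °C) gives 1-[4-methoxy-2,6-bis(methoxymethoxy)-3,5-bis(3-methylbut-2-en-1-yl)phenyl]ethan-1-one F3. Compound 5 with MOMCl and iPr2NEt in CH2Cl2 gives 4-methoxy-3-(methoxymethoxy)benzaldehyde F4. KOH in EtOH at rt condenses the two to (E)-1-[4-methoxy-2,6-bis(methoxymethoxy)-3,5-bis(3-methylbut-2-en-1-yl)phenyl]-3-[4-methoxy-3-(methoxymethoxy)phenyl]prop-2-en-1-one F5. HCl (1 M) in MeOH at 40 °C, mild enough to leave the prenyl groups uncyclised, unmasks 6.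

Step 1 (double C-prenylation). Over-alkylation to gem-diprenyl dienones and O-4 prenylation can depress the yield of 3 badly. The fallback sets out from 1 and comes back at 4, bypassing 3 and making step 2 unnecessary. Compound 1 is methylated first (Me2SO4 1 equiv, K2CO3, acetone) to 2',6'-dihydroxy-4'-methoxyacetophenone F6, which can also be bought. With O-4 capped, O-4 prenylation is impossible and dearomatising gem-dialkylation is less favoured. Nuclear prenylation of F6 with 2 (2.2 equiv) and NaOMe in MeOH at 0 °C → rt then places the two prenyl groups on the two free ring carbons and gives 4.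

**Further compounds**
F1 | step 4 | (E)-1-[2-hydroxy-4-methoxy-6-(methoxymethoxy)-3,5-bis(3-methylbut-2-en-1-yl)phenyl]-3-[4-methoxy-3-(methoxymethoxy)phenyl]prop-2-en-1-one | COCOc1cc(/C=C/C(=O)c2c(O)c(CC=C(C)C)c(OC)c(CC=C(C)C)c2OCOC)ccc1OC
F2 | step 4 | 3-hydroxy-7-methoxy-5-(methoxymethoxy)-2-[4-methoxy-3-(methoxymethoxy)phenyl]-6,8-bis(3-methylbut-2-en-1-yl)-4H-chromen-4-one | COCOc1cc(-c2oc3c(CC=C(C)C)c(OC)c(CC=C(C)C)c(OCOC)c3c(=O)c2O)ccc1OC
F3 | step 3 | 1-[4-methoxy-2,6-bis(methoxymethoxy)-3,5-bis(3-methylbut-2-en-1-yl)phenyl]ethan-1-one | CC(=O)c1c(OCOC)c(CC=C(C)C)c(OC)c(CC=C(C)C)c1OCOC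
F4 | step 3 | 4-methoxy-3-(methoxymethoxy)benzaldehyde | COCOc1cc(C=O)ccc1OC
F5 | step 3 | (E)-1-[4-methoxy-2,6-bis(methoxymethoxy)-3,5-bis(3-methylbut-2-en-1-yl)phenyl]-3-[4-methoxy-3-(methoxymethoxy)phenyl]prop-2-en-1-one | COCOc1cc(/C=C/C(=O)c2c(OCOC)c(CC=C(C)C)c(OC)c(CC=C(C)C)c2OCOC)ccc1OC
F6 | step 1 | 1-(2,6-dihydroxy-4-methoxyphenyl)ethan-1-one | CC(=O)c1c(O)cc(OC)cc1O
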